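Late in these runs the reading to watch is L: the leak of J into L is written with no way back, and it runs for as long as J stands in the flask.

    Z + E → Z.E (k1 = 0.25 L mol⁻¹ h⁻¹, Ea1 = 68.0 kJ mol⁻¹)
    J → L (k2 = 0.016 h⁻¹, Ea2 = 103 kJ mol⁻¹)
    E + Q ⇌ Z + J (K3 = 4.8, k3 = 55 L mol⁻¹ h⁻¹, Ea3 = 73.0 kJ mol⁻¹, ΔH3 = −33.0 kJ mol⁻¹)
    J + Q ⇌ Z + D (K4 = 24, k4 = 19 L mol⁻¹ h⁻¹, Ea4 = 76.0 kJ mol⁻¹, ΔH4 = 7.00 kJ mol⁻¹)
    (constants at 50 °C)

| flask | E | Q | Z | temperature | time | remark |
|---|---|---|---|---|---|---|
| violet | 0.010 M | 0.600 equiv (fed, over 2.5 d) | 5.00 equiv | 50 °C | 3.0 d | all else is in the flask from the start; the feed brings no volume worth counting |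
| grey | 0.010 M (fed, over 2.5 d) | 0.600 equiv | 5.00 equiv | 50 °C | 3.0 d | all else is in the flask from the start; the feed brings no volume worth counting |
| green | 0.010 M | 0.600 equiv (fed, over 2.5 d) | 5.00 equiv |  | 3.0 d | the addition at 20 °C, then warmed to 50 °C; the feed brings no volume worth counting |
| teal | 0.010 M | 0.600 equiv | 5.00 equiv | 50 °C | 3.0 d | everything together at the start |

1. the flask that comes out highest in share of D in D plus L, or "all alike" when all lie within 1.5 percentage points (violet / grey / green / teal / all alike)
2. share of D in D plus L at the end, violet
3. share of D in D plus L at the end, grey
4. share of D in D plus L at the end, green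
5. share of D in D plus L at the end, teal

- the constants hold at 50 °C; other temperatures follow from the activation energies and enthalpies

Two chemists argue over these flasks before any run. The racer looks at the fork at J, where Q carries J on to D and the leak carries it to L. With Q as charged, the ratio of the forward rate to D over the leak, a selectivity factor, is 7.12. That ratio promises 87.7% of D in D plus L. Teal has its whole Q and its whole E together from the start, so the racer backs teal and expects the slow feeds of Q to starve the fork.

The counter answers that D is not a safe place to be. With Z as charged, D returns to J at 0.0396 h⁻¹, faster than J leaks at 0.016 h⁻¹, so what reaches D can come back and face the leak again. The counter therefore counts turnovers. The leak constant at the temperature of the moment is multiplied by the time the average portion of the fed reagent has spent in the flask, as if that portion stood as J throughout, so the count is a measure of exposure and not an amount of L.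

In teal nothing is fed, so the average portion sits the full 3.0 d and the count is 1.15. In violet and grey the average portion arrives halfway through the feed, which gives 0.672. In green the leak constant at 20 °C is multiplied by 0.0198, so the cold stretch adds less than the warm 0.500 d, for a total of 0.201. This sum, the leak turnovers, is what I would commit to. It gives an order and no percentages: green has a smaller count than the feeds, the feeds a smaller count than teal, and violet and grey tie.

The forecast sides with the counter and names green, with 54% for violet, 55% for grey, 73% for green and 39% for teal, holding that when cold “the leak from J to L almost stops”.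

The simulation gives 52.2% for violet, 54.2% for grey, 73.1% for green and 42.4% for teal, so green stands highest and teal lowest, the order of the count, while violet and grey, tied in the count, lie 2 percentage points apart. The racer's ratio points the right way at equal count: green at 0.025 M of E keeps 0.201 turnovers and gives 80.4%, more than the 73.1% of green as charged. Green has not come to rest at its asked time. Read at 5.0 d, with 0.969 turnovers, it gives 46.9%. In green at 30.0 d, with a count of 10.6, L has gone from 3.41% to 23.8%, Z.E from 15.0% to 75.8%, D from 9.30% to 0.144%, and the share of D stands at 0.601%.

All constants are those of an exercise, and the outcome is calculated.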